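Ring A of the benzofuran is cut at C5–C6 and C7–C7a, so the benzo ring is grown last onto a fully substituted furan. The route exploits the C6 hydroxyl and the adjacent C5 prenyl group of ring A: this pair arises when a ketene carbon (C6) closes onto the outer end (C5) of a diene built from the furan C3a=C7a bond and a side-chain C4=C5 olefin. The precursor is a 2-diazoacetylfuran bearing, in furan numbering, an (E)-5-methylhexa-1,4-dienyl group at C3, methoxy at C4 and the protected aryl group at C5. In one operation it loses N2, rearranges, closes ring A and tautomerizes to the phenol.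

Key step: step 11

Remark: ring-A atoms are numbered as in the final benzofuran (C2–C7a). Every compound carrying the oxan-2-yl (THP) acetal is racemic at that carbon, the only stereocentre in any isolated compound; it is removed in step 12. The THP acetal is chosen because it leaves with pyridinium tosylate (PPTS), so no mineral acid meets the ortho-prenylphenol. Trimethylsilyldiazomethane replaces diazomethane.

Step 1
Reactants: 1 5-bromo-2-methoxyphenol
Product: 2 2-(5-bromo-2-methoxyphenoxy)oxane (racemic)
Conditions: 3,4-dihydro-2H-pyran (1.5 equiv), PPTS (0.1 equiv), CH2Cl2, 25 °C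
Reagents that add atoms: 3,4-dihydro-2H-pyran, C1CCOC=C1
Why: PPTS-catalysed addition of the phenol to the enol ether (tetrahydropyranylation) should mask the only acidic O–H as a base-stable acetal, whose new acetal centre forms racemic and needs no control.

Step 2
Reactants: 2 2-(5-bromo-2-methoxyphenoxy)oxane
Product: 3 2-[4-methoxy-3-(oxan-2-yloxy)phenyl]-4,4,5,5-tetramethyl-1,3,2-dioxaborolane (racemic)
Conditions: bis(pinacolato)diboron (1.1 equiv), PdCl2(dppf) (3 mol%), KOAc (3 equiv), 1,4-dioxane, 90 °C
Reagents that add atoms: bis(pinacolato)diboron, CC1(C)OB(OC1(C)C)B1OC(C)(C)C(C)(C)O1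
Why: Miyaura borylation, in which zerovalent palladium inserts into the aryl C–Br bond and acetate-assisted transmetalation delivers the boryl group, tolerates the acetal and the ethers.

Step 3
Reactants: 3 2-[4-methoxy-3-(oxan-2-yloxy)phenyl]-4,4,5,5-tetramethyl-1,3,2-dioxaborolane; 4 methyl 4,5-dibromofuran-2-carboxylate
Product: 5 methyl 4-bromo-5-[4-methoxy-3-(oxan-2-yloxy)phenyl]furan-2-carboxylate (racemic)
Conditions: Pd(PPh3)4 (5 mol%), Na2CO3 (2 M aq, 2.5 equiv), DME, 80 °C
Reagents that add atoms: none
Why: Suzuki–Miyaura coupling should be site-selective because oxidative addition is faster at the C5–Br bond, which is alpha to the ring oxygen and conjugated with the ester, than at C4–Br, as is established for 4,5-dibromo-2-furoates.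

Step 4
Reactants: 5 methyl 4-bromo-5-[4-methoxy-3-(oxan-2-yloxy)phenyl]furan-2-carboxylate
Product: 6 methyl 4-methoxy-5-[4-methoxy-3-(oxan-2-yloxy)phenyl]furan-2-carboxylate (racemic)
Conditions: NaOMe (5 equiv), CuI (0.2 equiv), MeOH/NMP, 100 °C
Reagents that add atoms: sodium methoxide, [Na+].[O-]C
Why: Ullmann-type C–O coupling, in which a copper methoxide species substitutes the remaining beta-bromide, should succeed because methoxide in methanol cannot scramble the methyl ester or harm the acetal.

Step 5
Reactants: 6 methyl 4-methoxy-5-[4-methoxy-3-(oxan-2-yloxy)phenyl]furan-2-carboxylate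
Product: 8 methyl 3-formyl-4-methoxy-5-[4-methoxy-3-(oxan-2-yloxy)phenyl]furan-2-carboxylate (racemic), via furylmagnesium chloride 7 (not isolated)
Conditions: TMPMgCl·LiCl (TMP = 2,2,6,6-tetramethylpiperidin-1-yl, 1.3 equiv), THF, −30 °C; then DMF (3 equiv), −30 to 0 °C; aq. NH4Cl
Reagents that add atoms: N,N-dimethylformamide, CN(C)C=O
Why: Directed magnesiation by the hindered magnesium amide removes the only ring proton, which is acidified and chelated by the flanking ester and methoxy groups, at a temperature where the ester is not attacked, and DMF then formylates the furylmagnesium species (Bouveault-type formylation).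

Step 6
Reactants: 9 5-bromo-2-methylpent-2-ene
Product: 10 5-[(4-methylpent-3-en-1-yl)sulfanyl]-1-phenyl-1H-tetrazole
Conditions: 1-phenyl-1H-tetrazole-5-thiol (1.05 equiv), K2CO3 (1.2 equiv), acetone, 56 °C
Reagents that add atoms: 1-phenyl-1H-tetrazole-5-thiol, Sc1nnnn1-c1ccccc1
Why: SN2 S-alkylation of the soft tetrazolethiolate by the primary homoallylic bromide.

Step 7
Reactants: 10 5-[(4-methylpent-3-en-1-yl)sulfanyl]-1-phenyl-1H-tetrazole
Product: 11 5-[(4-methylpent-3-en-1-yl)sulfonyl]-1-phenyl-1H-tetrazole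
Conditions: (NH4)6Mo7O24·4H2O (0.1 equiv), 30% aq. H2O2 (6 equiv), EtOH, 0 to 25 °C
Reagents that add atoms: hydrogen peroxide, OO
Why: Peroxomolybdate-catalysed sulfide-to-sulfone oxidation should be chemoselective because sulfur is far more nucleophilic toward the peroxo species than the trisubstituted olefin, which an organic peracid would epoxidize.

Step 8
Reactants: 11 5-[(4-methylpent-3-en-1-yl)sulfonyl]-1-phenyl-1H-tetrazole; 8 methyl 3-formyl-4-methoxy-5-[4-methoxy-3-(oxan-2-yloxy)phenyl]furan-2-carboxylate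
Product: 13 methyl 4-methoxy-5-[4-methoxy-3-(oxan-2-yloxy)phenyl]-3-[(1E)-5-methylhexa-1,4-dien-1-yl]furan-2-carboxylate (racemic at the acetal carbon), via potassium sulfonyl carbanion 12 (not isolated)
Conditions: 11 (1.2 equiv), KN(SiMe3)2 (1.15 equiv), DME, −60 °C; then 8, −60 to 25 °C; aq. NH4Cl
Reagents that add atoms: none
Why: Julia–Kocienski olefination (carbanion addition to the aldehyde, Smiles transfer of the tetrazole, anti elimination of SO2 and tetrazololate) should give the disubstituted olefin with (E) geometry, favoured by the potassium counter-ion in DME and by conjugation with the furan, while the much less electrophilic ester is left alone.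

Step 9
Reactants: 13 methyl 4-methoxy-5-[4-methoxy-3-(oxan-2-yloxy)phenyl]-3-[(1E)-5-methylhexa-1,4-dien-1-yl]furan-2-carboxylate
Product: 14 4-methoxy-5-[4-methoxy-3-(oxan-2-yloxy)phenyl]-3-[(1E)-5-methylhexa-1,4-dien-1-yl]furan-2-carboxylic acid (racemic at the acetal carbon)
Conditions: LiOH·H2O (3 equiv), THF/MeOH/H2O, 25 °C; then cold 0.5 M HCl to pH 4
Reagents that add atoms: lithium hydroxide, [Li+].[OH-]
Why: Saponification (BAc2) of the methyl ester leaves the acetal, the ethers and the skipped diene untouched, and brief cold acidification to pH 4 spares the acetal.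

Step 10
Reactants: 14 4-methoxy-5-[4-methoxy-3-(oxan-2-yloxy)phenyl]-3-[(1E)-5-methylhexa-1,4-dien-1-yl]furan-2-carboxylic acid
Product: 16 2-diazo-1-{4-methoxy-5-[4-methoxy-3-(oxan-2-yloxy)phenyl]-3-[(1E)-5-methylhexa-1,4-dien-1-yl]furan-2-yl}ethan-1-one (racemic at the acetal carbon), via mixed carbonic anhydride 15 (not isolated)
Conditions: ClCO2Et (1.1 equiv), Et3N (1.1 equiv), THF, −15 °C; then TMSCHN2 (2 M in hexanes, 2.5 equiv), MeCN, 0 to 25 °C, dark
Reagents that add atoms: trimethylsilyldiazomethane, C[Si](C)(C)C=[N+]=[N-]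
Why: Acylation of the nucleophilic diazo carbon by the mixed carbonic anhydride (the acylation stage of the Arndt–Eistert sequence, run with a safer diazomethane surrogate), followed by loss of the silyl group, should give the terminal diazoketone under neutral conditions.

Step 11
Reactants: 16 2-diazo-1-{4-methoxy-5-[4-methoxy-3-(oxan-2-yloxy)phenyl]-3-[(1E)-5-methylhexa-1,4-dien-1-yl]furan-2-yl}ethan-1-one
Product: 19 3-methoxy-2-[4-methoxy-3-(oxan-2-yloxy)phenyl]-5-(3-methylbut-2-en-1-yl)-1-benzofuran-6-ol (racemic at the acetal carbon), via furylketene 17 (not isolated), via 5H-benzofuran-6-one 18 (not isolated)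
Conditions: hv (blue LED, 440 nm), ClCH2CH2Cl (0.01 M, degassed), 25 °C; then 80 °C
Reagents that add atoms: none
Why: Excitation of the diazoketone expels N2 with concerted 1,2-shift of the furyl group (Wolff rearrangement), which makes the C7–C7a bond and ketene 17, whose C6=C7 bond, the furan C7a=C3a bond and the side-chain C4=C5 bond form a dienylketene held cis by the furan. The closest known reaction type is the Wolff rearrangement and dienylketene electrocyclization to a phenol that underlie the Danheiser benzannulation, applied here to a diazoketone that already carries both olefins. Ring A closes by a thermally allowed, disrotatory 6π-electrocyclization that joins C6 to C5 and gives dienone 18, which tautomerizes to the C6 phenol with return of furan aromaticity and gain of the benzene ring. C5 is stereogenic only in 18 and becomes planar on enolization, so no stereocentre has to be controlled. The step needs rearrangement to beat carbene addition to the neighbouring olefin, and unimolecular closure to beat capture of the ketene; direct photolysis in a dry aprotic solvent at high dilution, the fixed cis relation of the two arms and the (E)-olefin, which turns the prenyl-bearing terminus outward, should secure this.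

Step 12
Reactants: 19 3-methoxy-2-[4-methoxy-3-(oxan-2-yloxy)phenyl]-5-(3-methylbut-2-en-1-yl)-1-benzofuran-6-ol
Product: 20 2-(3-hydroxy-4-methoxyphenyl)-3-methoxy-5-(3-methylbut-2-en-1-yl)-1-benzofuran-6-ol
Conditions: PPTS (0.2 equiv), MeOH, 40 °C
Reagents that add atoms: none
Why: PPTS-catalysed transacetalization to methanol should remove the aryl THP acetal at an acidity too low to protonate the prenyl olefin and close it onto the neighbouring C6 phenol as a chroman, or to hydrolyse the 3-methoxy enol ether.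

Compound list
1 | 5-bromo-2-methoxyphenol | COc1ccc(Br)cc1O | starting material
2 | 2-(5-bromo-2-methoxyphenoxy)oxane (racemic) | COc1ccc(Br)cc1OC1CCCCO1 | intermediate
3 | 2-[4-methoxy-3-(oxan-2-yloxy)phenyl]-4,4,5,5-tetramethyl-1,3,2-dioxaborolane (racemic) | COc1ccc(B2OC(C)(C)C(C)(C)O2)cc1OC1CCCCO1 | intermediate
4 | methyl 4,5-dibromofuran-2-carboxylate | COC(=O)c1cc(Br)c(Br)o1 | starting material
5 | methyl 4-bromo-5-[4-methoxy-3-(oxan-2-yloxy)phenyl]furan-2-carboxylate (racemic) | COC(=O)c1cc(Br)c(-c2ccc(OC)c(OC3CCCCO3)c2)o1 | intermediate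
6 | methyl 4-methoxy-5-[4-methoxy-3-(oxan-2-yloxy)phenyl]furan-2-carboxylate (racemic) | COC(=O)c1cc(OC)c(-c2ccc(OC)c(OC3CCCCO3)c2)o1 | intermediate
7 | {4-methoxy-2-(methoxycarbonyl)-5-[4-methoxy-3-(oxan-2-yloxy)phenyl]furan-3-yl}magnesium chloride (LiCl complex) | COC(=O)c1oc(-c2ccc(OC)c(OC3CCCCO3)c2)c(OC)c1[Mg]Cl | intermediate (not isolated)
8 | methyl 3-formyl-4-methoxy-5-[4-methoxy-3-(oxan-2-yloxy)phenyl]furan-2-carboxylate (racemic) | COC(=O)c1oc(-c2ccc(OC)c(OC3CCCCO3)c2)c(OC)c1C=O | intermediate
9 | 5-bromo-2-methylpent-2-ene | CC(C)=CCCBr | starting material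
10 | 5-[(4-methylpent-3-en-1-yl)sulfanyl]-1-phenyl-1H-tetrazole | CC(C)=CCCSc1nnnn1-c1ccccc1 | intermediate
11 | 5-[(4-methylpent-3-en-1-yl)sulfonyl]-1-phenyl-1H-tetrazole | CC(C)=CCCS(=O)(=O)c1nnnn1-c1ccccc1 | intermediate
12 | potassium 4-methyl-1-[(1-phenyl-1H-tetrazol-5-yl)sulfonyl]pent-3-en-1-ide | [K+].CC(C)=CC[CH-]S(=O)(=O)c1nnnn1-c1ccccc1 | intermediate (not isolated)
13 | methyl 4-methoxy-5-[4-methoxy-3-(oxan-2-yloxy)phenyl]-3-[(1E)-5-methylhexa-1,4-dien-1-yl]furan-2-carboxylate (racemic at the acetal carbon) | COC(=O)c1oc(-c2ccc(OC)c(OC3CCCCO3)c2)c(OC)c1/C=C/CC=C(C)C | intermediate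
14 | 4-methoxy-5-[4-methoxy-3-(oxan-2-yloxy)phenyl]-3-[(1E)-5-methylhexa-1,4-dien-1-yl]furan-2-carboxylic acid (racemic at the acetal carbon) | OC(=O)c1oc(-c2ccc(OC)c(OC3CCCCO3)c2)c(OC)c1/C=C/CC=C(C)C | intermediate
15 | ethyl carbonic 4-methoxy-5-[4-methoxy-3-(oxan-2-yloxy)phenyl]-3-[(1E)-5-methylhexa-1,4-dien-1-yl]furan-2-carboxylic anhydride | CCOC(=O)OC(=O)c1oc(-c2ccc(OC)c(OC3CCCCO3)c2)c(OC)c1/C=C/CC=C(C)C | intermediate (not isolated)
16 | 2-diazo-1-{4-methoxy-5-[4-methoxy-3-(oxan-2-yloxy)phenyl]-3-[(1E)-5-methylhexa-1,4-dien-1-yl]furan-2-yl}ethan-1-one (racemic at the acetal carbon) | [N-]=[N+]=CC(=O)c1oc(-c2ccc(OC)c(OC3CCCCO3)c2)c(OC)c1/C=C/CC=C(C)C | intermediate (key-step precursor)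
17 | 2-{4-methoxy-5-[4-methoxy-3-(oxan-2-yloxy)phenyl]-3-[(1E)-5-methylhexa-1,4-dien-1-yl]furan-2-yl}ethen-1-one (furylketene) | O=C=Cc1oc(-c2ccc(OC)c(OC3CCCCO3)c2)c(OC)c1/C=C/CC=C(C)C | intermediate (not isolated)
18 | 3-methoxy-2-[4-methoxy-3-(oxan-2-yloxy)phenyl]-5-(3-methylbut-2-en-1-yl)-1-benzofuran-6(5H)-one (C5 unspecified, transient) | COC1=C(c2ccc(OC)c(OC3CCCCO3)c2)OC2=CC(=O)C(CC=C(C)C)C=C12 | intermediate (not isolated)
19 | 3-methoxy-2-[4-methoxy-3-(oxan-2-yloxy)phenyl]-5-(3-methylbut-2-en-1-yl)-1-benzofuran-6-ol (racemic at the acetal carbon) | COc1ccc(-c2oc3cc(O)c(CC=C(C)C)cc3c2OC)cc1OC1CCCCO1 | intermediate (key-step product)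
20 | 2-(3-hydroxy-4-methoxyphenyl)-3-methoxy-5-(3-methylbut-2-en-1-yl)-1-benzofuran-6-ol | COc1ccc(-c2oc3cc(O)c(CC=C(C)C)cc3c2OC)cc1O | target

Total step count: 12.
Longest linear sequence: 10 steps (1 → 2 → 3 → 5 → 6 → 8 → 13 → 14 → 16 → 19 → 20); the sulfone branch (9 → 10 → 11) adds 2 steps.

Steps most likely to fail

Step 11. The ketene may be captured by the phenol already formed or by a second ketene before it closes, or the excited diazoketone may react as a carbene with the neighbouring C4=C5 olefin instead of rearranging. The fallback sets out from diazoketone 16 and generates the ketene without photochemistry and at a controlled, very low concentration. A silver-catalysed Wolff rearrangement in wet solvent (PhCO2Ag cat., Et3N, THF/H2O, 25 °C, dark; Arndt–Eistert homologation) would give 2-{4-methoxy-5-[4-methoxy-3-(oxan-2-yloxy)phenyl]-3-[(1E)-5-methylhexa-1,4-dien-1-yl]furan-2-yl}acetic acid F1. 1-Chloro-N,N,2-trimethylprop-1-en-1-amine in CH2Cl2 at 0 °C would convert it under neutral conditions into 2-{4-methoxy-5-[4-methoxy-3-(oxan-2-yloxy)phenyl]-3-[(1E)-5-methylhexa-1,4-dien-1-yl]furan-2-yl}acetyl chloride F2. Slow addition of this chloride to Et3N in toluene at 80 °C would release ketene 17 by dehydrochlorination, so that closure through 18 should outrun every bimolecular path. The route is rejoined at 19.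

Step 4. Substitution at the hindered C4–Br bond may be slow, so that reductive loss of bromine and attack on the ester take over. The fallback sets out from bromide 5 and makes the C–O bond by oxidation of a C–B bond instead of by C–O coupling. Miyaura borylation (bis(pinacolato)diboron, PdCl2(dppf), KOAc, dioxane, 90 °C) would give methyl 5-[4-methoxy-3-(oxan-2-yloxy)phenyl]-4-(4,4,5,5-tetramethyl-1,3,2-dioxaborolan-2-yl)furan-2-carboxylate F3. Oxidation (NaBO3·4H2O, THF/H2O, 25 °C) would give methyl 4-hydroxy-5-[4-methoxy-3-(oxan-2-yloxy)phenyl]furan-2-carboxylate F4, in equilibrium with its furan-3(2H)-one tautomer. O-Methylation with the hard electrophile Me2SO4 (K2CO3, acetone) would lead back to 6.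

Step 8. The intermediate beta-alkoxide may close onto the neighbouring methyl ester before the Smiles shift, and the olefin geometry may erode. The fallback sets out from bromide 9 and aldehyde 8 and uses a phosphorus ylide, whose oxaphosphetane offers no free alkoxide. Heating 9 with PPh3 (MeCN, 80 °C) would give (4-methylpent-3-en-1-yl)triphenylphosphonium bromide F5. Its ylide (NaN(SiMe3)2, THF, −78 °C) and aldehyde 8 would give by Wittig reaction mainly methyl 4-methoxy-5-[4-methoxy-3-(oxan-2-yloxy)phenyl]-3-[(1Z)-5-methylhexa-1,4-dien-1-yl]furan-2-carboxylate F6. Iodine-catalysed equilibration (I2 cat., CH2Cl2, daylight) would convert the (Z)-olefin into the conjugated (E)-isomer 13, where the route is rejoined.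

Further compounds
F1 | step 11 | 2-{4-methoxy-5-[4-methoxy-3-(oxan-2-yloxy)phenyl]-3-[(1E)-5-methylhexa-1,4-dien-1-yl]furan-2-yl}acetic acid (racemic at the acetal carbon) | OC(=O)Cc1oc(-c2ccc(OC)c(OC3CCCCO3)c2)c(OC)c1/C=C/CC=C(C)C
F2 | step 11 | 2-{4-methoxy-5-[4-methoxy-3-(oxan-2-yloxy)phenyl]-3-[(1E)-5-methylhexa-1,4-dien-1-yl]furan-2-yl}acetyl chloride (racemic at the acetal carbon) | ClC(=O)Cc1oc(-c2ccc(OC)c(OC3CCCCO3)c2)c(OC)c1/C=C/CC=C(C)C
F3 | step 4 | methyl 5-[4-methoxy-3-(oxan-2-yloxy)phenyl]-4-(4,4,5,5-tetramethyl-1,3,2-dioxaborolan-2-yl)furan-2-carboxylate (racemic) | COC(=O)c1cc(B2OC(C)(C)C(C)(C)O2)c(-c2ccc(OC)c(OC3CCCCO3)c2)o1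
F4 | step 4 | methyl 4-hydroxy-5-[4-methoxy-3-(oxan-2-yloxy)phenyl]furan-2-carboxylate (racemic) | COC(=O)c1cc(O)c(-c2ccc(OC)c(OC3CCCCO3)c2)o1
F5 | step 8 | (4-methylpent-3-en-1-yl)triphenylphosphonium bromide | CC(C)=CCC[P+](c1ccccc1)(c1ccccc1)c1ccccc1.[Br-]
F6 | step 8 | methyl 4-methoxy-5-[4-methoxy-3-(oxan-2-yloxy)phenyl]-3-[(1Z)-5-methylhexa-1,4-dien-1-yl]furan-2-carboxylate (racemic at the acetal carbon) | COC(=O)c1oc(-c2ccc(OC)c(OC3CCCCO3)c2)c(OC)c1/C=C\CC=C(C)C
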